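**Retrosynthetic overview**

1. Locants (daucane, used for all intermediates): C1 = ring-fusion C–CH3, C2/C3 = CH2, C4 = C(OH)iPr, C5 = ring-fusion CH, C6 = C–O(ester), C7=C8(CH3), C9 = CH(OH), C10 = CH2. Endgame disconnections: aryl O–Si, C9–OH (allylic hydroxylation steered by the C6 ester), C6 ester, C6–OH (reduction directed by the C4–OH), leading back to enone 14.
2. Enabling feature: in 14 the C6 carbonyl carbon is bonded to C5, and C5 to the quaternary C1. A ketone flanking the C1–C5 fusion bond of the cyclopentane (C1–C2–C3–C4–C5) is the retron of a pinacol-type 1,2-shift of C1 from C6 to C5. The precursor is cis-decalin 13, whose ring C1–C2–C3–C4–C5–C6 carries an all-cis C4,C5,C6-triol with C5 as the equatorial mesylate; the shift contracts this cyclohexane to the cyclopentane, enlarges the cyclohexene (C1, C6–C10) to the cycloheptenone and sets C5.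
3. Triol: C6–O from nucleophilic epoxidation of dienone 6 on the face of the angular methyl and reductive opening (enolate trapped as triflate, later CH3); C4–O and C5–O from dihydroxylation directed by the C6–OH.
4. Dienone 6 from (+)-dihydrocarvone and methyl vinyl ketone: the isopropenyl stereocentre sets the quaternary C1 in the annulation and is then erased by conjugative isomerisation.
5. Ring order: cyclohexane (chiral pool), then the second six-membered ring (annulation), then step 8 turns the 6-6 system into the 5-7 system (cyclopentane by contraction, cycloheptene by expansion).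

Key step: step 8

Remark: commercial (+)-dihydrocarvone is a mixture of epimers at the methyl-bearing carbon; this is immaterial because that carbon becomes the enolate carbon in step 1.

Step 1
Reactants: 1 (+)-dihydrocarvone; 2 methyl vinyl ketone
Product: 4 cis-ketol (4aR,7R,8aR)-8a-hydroxy-4a-methyl-7-(prop-1-en-2-yl)octahydronaphthalen-2(1H)-one, via Michael adduct 3 (not isolated)
Conditions: KOH (0.1 equiv), EtOH, −10 to 0 °C; crystallisation
Reagents that add atoms: none
Why: Robinson-type Michael addition and intramolecular aldol addition stopped at the ketol: the more substituted enolate should add by axial attack, placing the new chain cis to the equatorial isopropenyl group (sets C1), the tethered methyl-ketone enolate closes the ring on its own face (sets C6, OH cis to the angular methyl), and crystallisation should remove the minor C1 epimer before the controlling centre is erased.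

Step 2
Reactants: 4 cis-ketol
Product: 6 dienone (4aR)-4a-methyl-7-(propan-2-yl)-4,4a,5,6-tetrahydronaphthalen-2(3H)-one, via enone 5 (not isolated)
Conditions: TsOH·H2O (0.2 equiv), toluene, reflux (Dean–Stark)
Reagents that add atoms: none
Why: Acid-catalysed aldol dehydration followed by proton-mediated migration of the isopropenyl double bond into conjugation (through the isopropylidene isomer and the extended dienol) should end in the linear dienone as thermodynamic sink; the C4 centre is erased on purpose and the quaternary C1 cannot epimerise.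

Step 3
Reactants: 6 dienone
Product: 7 epoxy dienone (C6–C7 epoxide with the oxygen cis to the angular methyl)
Conditions: 30% H2O2, NaOH (aq), MeOH, 0 °C
Reagents that add atoms: hydrogen peroxide OO
Why: Weitz–Scheffer nucleophilic epoxidation: hydroperoxide should add 1,4 at C6 (the δ-carbon C4 is blocked by isopropyl) and close the epoxide on the face of the angular methyl, the usual outcome for 4a-methyl octalones (sets C6 and C7).

Step 4
Reactants: 7 epoxy dienone
Product: 9 hydroxy dienyl triflate (4aR,8aR)-8a-hydroxy-4a-methyl-7-(propan-2-yl)-3,4,4a,5,6,8a-hexahydronaphthalen-2-yl trifluoromethanesulfonate, via dilithium alkoxide enolate 8 (not isolated)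
Conditions: LiDBB (2.1 equiv), THF, −78 °C; then PhNTf2, −78 to 0 °C; aq NH4Cl
Reagents that add atoms: N-phenylbis(trifluoromethanesulfonimide) O=S(=O)(N(c1ccccc1)S(=O)(=O)C(F)(F)F)C(F)(F)F
Why: Reductive cleavage of the Cα–O bond of the α,β-epoxy ketone gives the β-alkoxy enolate with its double bond fixed at C7=C8, and O-triflation traps this regioisomer; the C6–O bond is untouched, so C6 keeps its configuration.

Step 5
Reactants: 9 hydroxy dienyl triflate
Product: 11 all-cis triol triflate, via osmate ester 10 (not isolated)
Conditions: OsO4 (1.05 equiv), TMEDA (1.1 equiv), CH2Cl2, −78 °C; then sat. aq Na2SO3, THF, 50 °C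
Reagents that add atoms: osmium tetroxide O=[Os](=O)(=O)=O
Why: Hydroxyl-directed dihydroxylation with OsO4·TMEDA: hydrogen bonding of the tertiary allylic C6–OH to an oxo ligand should deliver both oxygens to C4=C5 on the face of that hydroxyl (sets C4 and C5), while the electron-poor enol triflate double bond is not osmylated.

Step 6
Reactants: 11 all-cis triol triflate
Product: 12 all-cis triol (4a,7-dimethyl-2-(propan-2-yl)-1,2,3,4,4a,5,6,8a-octahydronaphthalene-1,2,8a-triol)
Conditions: MeMgBr (6 equiv), Fe(acac)3 (10 mol %), THF/NMP, −20 to 0 °C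
Reagents that add atoms: methylmagnesium bromide C[Mg]Br
Why: Iron-catalysed Kumada cross-coupling of the alkenyl triflate with methylmagnesium bromide, the hydroxyls being carried as magnesium alkoxides; no stereocentre is involved.

Step 7
Reactants: 12 all-cis triol
Product: 13 C5 mesylate
Conditions: MsCl (1.1 equiv), Et3N, CH2Cl2, −30 °C
Reagents that add atoms: methanesulfonyl chloride CS(=O)(=O)Cl
Why: Sulfonylation of the only secondary hydroxyl (C5–OH, equatorial) beside two tertiary ones; the C5–O bond is kept, so the mesylate stays cis to the angular methyl.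

Step 8
Reactants: 13 C5 mesylate
Product: 14 hydroazulenone (3R,3aR,8aS)-3-hydroxy-6,8a-dimethyl-3-(propan-2-yl)-2,3,3a,7,8,8a-hexahydroazulen-4(1H)-one
Conditions: LiClO4 (5 equiv), CaCO3 (5 equiv), THF, 50 °C
Reagents that add atoms: none
Why: Pinacol-type (semipinacol) 1,2-shift under buffered solvolysis: as the equatorial C5 mesylate ionises, the antiperiplanar C6–C1 ring-fusion bond migrates to C5 and the tertiary C6 carbinol collapses to the ketone. The closest known reaction type is the rearrangement of decalin cis-1,2-diol monosulfonates to hydroazulenones. Both rings arise from the alkyl shift itself and not from a cyclisation: the cyclopentane by one-carbon contraction of the cyclohexane C1–C6 (C1 moves from C6 to C5 and closes C1–C5), the cycloheptenone by the matching one-carbon enlargement of the cyclohexene (C5 is inserted between C6 and C1). C5 is set by inversion at the migration terminus (backside displacement of the mesylate, which is cis to the angular methyl, so H5 ends trans to it), C1 migrates with retention and C4 is untouched, which gives the trans-fused C1/C4/C5 array of the target. The step needs C1 and nothing else to migrate: the chair of the cis-decalin (equatorial isopropyl, 1,3-diaxial C4 and C6 hydroxyls) holds the mesylate equatorial, so only the ring bonds C6–C1 and C4–C3 are antiperiplanar to it, while C7 and both oxygens are gauche and C4 and C6 carry no hydrogen (vinyl shift, homoallyl participation, epoxide closure and elimination are excluded). Between the two aligned bonds C1 should win because the C6 carbinol is allylic, so its carbonyl develops in conjugation with C7=C8, and because C1 is quaternary whereas C3 is a CH2.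

Step 9
Reactants: 14 hydroazulenone
Product: 15 diol (3R,3aS,4S,8aS)-6,8a-dimethyl-3-(propan-2-yl)-1,2,3,3a,4,7,8,8a-octahydroazulene-3,4-diol
Conditions: Me4NBH(OAc)3 (5 equiv), MeCN/AcOH (1:1), −30 to 0 °C
Reagents that add atoms: none
Why: Evans–Saksena reduction: the C4–OH exchanges onto boron and delivers hydride intramolecularly to the face of the C6 carbonyl on which it lies, so the new C6–OH should be trans to the C4–OH (1,3-anti) and cis to H5, as in the target; the enone is reduced 1,2.

Step 10
Reactants: 16 vanillic acid
Product: 18 4-(tert-butyldimethylsilyloxy)-3-methoxybenzoic acid, via bis-silylated vanillic acid 17 (not isolated)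
Conditions: TBSCl (2.5 equiv), imidazole, DMF, rt; then AcOH/THF/H2O, rt
Reagents that add atoms: tert-butyldimethylsilyl chloride CC(C)(C)[Si](C)(C)Cl
Why: Silylation of phenol and carboxylic acid, then selective hydrolysis of the labile silyl ester; no stereocentre.

Step 11
Reactants: 15 diol; 18 4-(tert-butyldimethylsilyloxy)-3-methoxybenzoic acid
Product: 20 C6 ester (silyl-protected vanillate of 15), via Yamaguchi mixed anhydride 19 (not isolated)
Conditions: 2,4,6-trichlorobenzoyl chloride, Et3N, THF, rt; then 15, DMAP, toluene, 50 °C
Reagents that add atoms: none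
Why: Yamaguchi esterification: the secondary allylic C6–OH is acylated while the tertiary C4–OH is inert, with retention at C6.

Step 12
Reactants: 20 C6 ester
Product: 21 C9 allylic alcohol (O-silylated target)
Conditions: SeO2 (0.5 equiv), t-BuOOH (3 equiv), CH2Cl2, rt
Reagents that add atoms: selenium dioxide O=[Se]=O (transfers the oxygen, catalytic); tert-butyl hydroperoxide CC(C)(C)OO (terminal oxidant)
Why: Riley-type allylic hydroxylation (ene reaction, then [2,3]-sigmatropic shift): selenium should bond to the less substituted C7 on the face anti to the adjacent C6 aroyloxy group, take hydrogen from the ring CH2 at the more substituted end (C9 rather than the methyl group) and pass oxygen suprafacially to C9, so the C9–OH ends trans to the C6 ester (sets C9).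

Step 13
Reactants: 21 C9 allylic alcohol
Product: 22 target CNP0189996.3
Conditions: TBAF (1.1 equiv), AcOH (1.1 equiv), THF, 0 °C
Reagents that add atoms: none
Why: Fluoride cleavage of the aryl silyl ether under buffered conditions, which should leave the ester, the allylic alcohol and all stereocentres untouched.

**Compound list**

1 | (+)-dihydrocarvone, (2R,5R)-2-methyl-5-(prop-1-en-2-yl)cyclohexan-1-one | C[C@@H]1CC[C@@H](C(C)=C)CC1=O | starting material
2 | methyl vinyl ketone (but-3-en-2-one) | CC(=O)C=C | starting material
3 | Michael adduct, (2R,5R)-2-methyl-2-(3-oxobutyl)-5-(prop-1-en-2-yl)cyclohexan-1-one | CC(=O)CC[C@@]1(C)CC[C@@H](C(C)=C)CC1=O | intermediate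
4 | cis-ketol, (4aR,7R,8aR)-8a-hydroxy-4a-methyl-7-(prop-1-en-2-yl)octahydronaphthalen-2(1H)-one (OH cis to the angular methyl, isopropenyl trans to it) | O=C1CC[C@@]2(C)CC[C@@H](C(C)=C)C[C@@]2(O)C1 | intermediate
5 | enone, (4aR,7R)-4a-methyl-7-(prop-1-en-2-yl)-4,4a,5,6,7,8-hexahydronaphthalen-2(3H)-one | O=C1CC[C@@]2(C)CC[C@@H](C(C)=C)CC2=C1 | intermediate
6 | dienone, (4aR)-4a-methyl-7-(propan-2-yl)-4,4a,5,6-tetrahydronaphthalen-2(3H)-one | CC(C)C1=CC2=CC(=O)CC[C@@]2(C)CC1 | intermediate
7 | epoxy dienone, (1S,4aR,8aS)-1,8a-epoxy-4a-methyl-7-(propan-2-yl)-1,4,4a,5,6,8a-hexahydronaphthalen-2(3H)-one (epoxide oxygen cis to the angular methyl) | CC(C)C1=C[C@@]23O[C@@H]2C(=O)CC[C@@]3(C)CC1 | intermediate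
8 | dilithium salt of the C6 alkoxide and C7=C8 enolate | [Li+].[Li+].CC(C)C1=C[C@@]2([O-])C=C([O-])CC[C@@]2(C)CC1 | intermediate
9 | hydroxy dienyl triflate, (4aR,8aR)-8a-hydroxy-4a-methyl-7-(propan-2-yl)-3,4,4a,5,6,8a-hexahydronaphthalen-2-yl trifluoromethanesulfonate (OH cis to the angular methyl) | CC(C)C1=C[C@@]2(O)C=C(OS(=O)(=O)C(F)(F)F)CC[C@@]2(C)CC1 | intermediate
10 | osmate(VI) ester of the C4,C5-diol, TMEDA complex | CC(C)[C@@]1(O[Os-2]3(=O)(=O)([N+](C)(C)CC[N+]3(C)C)O4)[C@H]4[C@@]2(O)C=C(OS(=O)(=O)C(F)(F)F)CC[C@@]2(C)CC1 | intermediate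
11 | all-cis triol triflate, 1,2,8a-trihydroxy-4a-methyl-2-(propan-2-yl)-1,2,3,4,4a,5,6,8a-octahydronaphthalen-7-yl trifluoromethanesulfonate (three OH and the 4a-methyl on one face) | CC(C)[C@@]1(O)[C@H](O)[C@@]2(O)C=C(OS(=O)(=O)C(F)(F)F)CC[C@@]2(C)CC1 | intermediate
12 | all-cis triol, 4a,7-dimethyl-2-(propan-2-yl)-1,2,3,4,4a,5,6,8a-octahydronaphthalene-1,2,8a-triol (three OH and the 4a-methyl on one face) | CC(C)[C@@]1(O)[C@H](O)[C@@]2(O)C=C(C)CC[C@@]2(C)CC1 | intermediate
13 | C5 mesylate, 2,8a-dihydroxy-4a,7-dimethyl-2-(propan-2-yl)-1,2,3,4,4a,5,6,8a-octahydronaphthalen-1-yl methanesulfonate (OMs, both OH and the 4a-methyl on one face) | CC(C)[C@@]1(O)[C@H](OS(C)(=O)=O)[C@@]2(O)C=C(C)CC[C@@]2(C)CC1 | intermediate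
14 | hydroazulenone, (3R,3aR,8aS)-3-hydroxy-6,8a-dimethyl-3-(propan-2-yl)-2,3,3a,7,8,8a-hexahydroazulen-4(1H)-one (trans ring fusion, OH cis to the angular methyl) | O=C1C=C(C)CC[C@@]2(C)CC[C@@](O)(C(C)C)[C@H]12 | intermediate
15 | diol, (3R,3aS,4S,8aS)-6,8a-dimethyl-3-(propan-2-yl)-1,2,3,3a,4,7,8,8a-octahydroazulene-3,4-diol | O[C@H]1C=C(C)CC[C@@]2(C)CC[C@@](O)(C(C)C)[C@H]12 | intermediate
16 | vanillic acid (4-hydroxy-3-methoxybenzoic acid) | COc1cc(C(=O)O)ccc1O | starting material
17 | tert-butyldimethylsilyl 4-(tert-butyldimethylsilyloxy)-3-methoxybenzoate | COc1cc(C(=O)O[Si](C)(C)C(C)(C)C)ccc1O[Si](C)(C)C(C)(C)C | intermediate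
18 | 4-(tert-butyldimethylsilyloxy)-3-methoxybenzoic acid | COc1cc(C(=O)O)ccc1O[Si](C)(C)C(C)(C)C | intermediate
19 | mixed anhydride of 18 with 2,4,6-trichlorobenzoic acid | COc1cc(C(=O)OC(=O)c2c(Cl)cc(Cl)cc2Cl)ccc1O[Si](C)(C)C(C)(C)C | intermediate
20 | C6 ester, 4-(tert-butyldimethylsilyloxy)-3-methoxybenzoate of the C6 hydroxyl of 15 | COc1cc(C(=O)O[C@H]2C=C(C)CC[C@@]3(C)CC[C@@](O)(C(C)C)[C@H]23)ccc1O[Si](C)(C)C(C)(C)C | intermediate
21 | C9 allylic alcohol, O-tert-butyldimethylsilyl ether of the target (C9–OH trans to the C6 ester) | COc1cc(C(=O)O[C@H]2C=C(C)[C@H](O)C[C@@]3(C)CC[C@@](O)(C(C)C)[C@H]23)ccc1O[Si](C)(C)C(C)(C)C | intermediate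
22 | CNP0189996.3 | COc1cc(C(=O)O[C@H]2C=C(C)[C@H](O)C[C@@]3(C)CC[C@@](O)(C(C)C)[C@H]23)ccc1O | target

**Totals**

Total step count: 13. Longest linear sequence: 12 steps (steps 1–9 and 11–13 from 1); step 10 prepares the acid partner.

**Steps most likely to fail**

Step 8. The shift may take the other antiperiplanar ring bond: the free C4 hydroxyl can push C3 onto C5, and the tertiary β-hydroxy ketone formed can suffer retro-aldol cleavage.

Step 12. Oxygen may be delivered to the wrong face of C9, to the methyl group, or the alcohol may be over-oxidised. The fallback sets C9 by reagent control; it sets out from 20 and returns at 21. The crude SeO2/t-BuOOH product is oxidised with Dess–Martin periodinane so that all C9-oxygenated material converges on the C9 enone F1. CBS reduction with the (S)-methyl oxazaborolidine and BH3·SMe2 (the methyl-substituted alkenyl group acting as the large substituent) should then give 21.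

Step 9. Intramolecular hydride delivery may be lost (slow ligand exchange at the tertiary hydroxyl), so that external hydride attacks the opposite face; acid may also dehydrate the β-hydroxy ketone. The fallback accepts the opposite facial selectivity and corrects it by inversion; it sets out from 14 and returns at 20. Luche reduction (NaBH4, CeCl3·7H2O, MeOH, −78 °C) from the exposed face anti to the angular methyl should give the C6-epimeric diol F2. Mitsunobu esterification of F2 with acid 18 (PPh3, DIAD, toluene, 0 °C) inverts C6 and gives 20.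

**Further compounds**

F1 | step 12 | C9 enone (9-oxo derivative of 20) | COc1cc(C(=O)O[C@H]2C=C(C)C(=O)C[C@@]3(C)CC[C@@](O)(C(C)C)[C@H]23)ccc1O[Si](C)(C)C(C)(C)C
F2 | step 9 | C6-epimeric diol (C6 epimer of 15) | O[C@@H]1C=C(C)CC[C@@]2(C)CC[C@@](O)(C(C)C)[C@H]12
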